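**Retrosynthetic overview**
1. Cyclointegrin comes from its 5-O-methyl ether by a chelation-controlled demethylation (last step). The oxocine (ring D) is opened at O–C3'': a tertiary cation at C3'' is captured by the 2'-OH of a 3-(3-hydroxy-3-methylbutyl)flavone.
2. The key disconnection is C4–C3 of the pyranone (ring C). The formyl carbon of a 2-(propargyloxy)benzaldehyde is inverted to an acyl anion equivalent (Breslow enaminol) and adds to the alkyne carbon as acceptor. A C2-to-C1'' hydrogen shift then gives the flavone, so the alkyne supplies the C2=C3 unsaturation and leaves no trace.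
3. The aryl propargyl ether (O1–C2 bond) comes from a Mitsunobu reaction of 2-hydroxy-4,6-dimethoxybenzaldehyde (ring A) with a benzylic propargylic carbinol.
4. The carbinol (C2–C3 bond) comes from the acetylide of 2-methylpent-4-yn-2-ol (C3 plus all five side-chain carbons) and 2,4-bis(benzyloxy)benzaldehyde (ring B).
5. Ring order: rings A and B are bought, ring C is formed in step 3, ring D in step 4.

Atom labels: flavone numbering (O1, C2, C3, C4; ring B primed); side chain C1''H2–C2''H2–C3''Me2.

Assumption: the SMILES holds no stereocentre, stereo double bond or fixed axis, so cyclointegrin is treated as achiral (the twisted oxocine is taken to invert at room temperature) and there is no enantiomer to select; chiral intermediates are racemic and their stereo elements are erased in step 3.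

**Step 1**
Reactants: 1 2-methylpent-4-yn-2-ol; 2 2,4-bis(benzyloxy)benzaldehyde
Product: 4 rac-1-[2,4-bis(benzyloxy)phenyl]-5-methylhex-2-yne-1,5-diol, via dilithio alkynolate 3 (not isolated)
Conditions: n-BuLi (2.1 equiv per 1), THF, −78 to 0 °C; add 2, −78 °C to rt; H2O quench
Reagents that add atoms: none
Why: This is a 1,2-addition of a lithium acetylide to an aldehyde, in which the second equivalent of n-BuLi metalates the alkyne C–H of the lithium alkoxide, the acetylide attacks only the formyl group of 2, and the new carbinol centre (later C2) forms racemic, which is harmless because it becomes sp2 in 9.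

**Step 2**
Reactants: 4 rac-1-[2,4-bis(benzyloxy)phenyl]-5-methylhex-2-yne-1,5-diol; 5 2-hydroxy-4,6-dimethoxybenzaldehyde
Product: 6 rac-2-({1-[2,4-bis(benzyloxy)phenyl]-5-hydroxy-5-methylhex-2-yn-1-yl}oxy)-4,6-dimethoxybenzaldehyde
Conditions: PPh3, DIAD, toluene, 0 °C to rt
Reagents that add atoms: none
Why: In this Mitsunobu etherification only the secondary carbinol gives a reactive alkoxyphosphonium salt (the tertiary one is inert), the chelated phenol of 5 is acidic enough to protonate the betaine, C2 has no β-hydrogen for elimination, and any loss of configuration through the stabilised benzylic propargylic cation does not matter for a racemic centre that is flattened later.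

**Step 3**
Reactants: 6 rac-2-({1-[2,4-bis(benzyloxy)phenyl]-5-hydroxy-5-methylhex-2-yn-1-yl}oxy)-4,6-dimethoxybenzaldehyde
Product: 9 2-[2,4-bis(benzyloxy)phenyl]-3-(3-hydroxy-3-methylbutyl)-5,7-dimethoxy-4H-chromen-4-one, via Breslow enaminol 7 (not isolated), via E-alkylideneflavanone 8 (not isolated)
Conditions: 3-mesityl-4,5-dimethylthiazolium perchlorate (10 mol %), K2CO3 (20 mol %), 1,4-dioxane, 80 °C; then DBU (1 equiv), 100 °C, same flask
Reagents that add atoms: none
Why: Proposed new method: the thiazol-2-ylidene adds to the formyl group (ortho-alkoxy groups favour this adduct) and a proton shift gives enaminol 7, in which the former carbonyl carbon C4 is an acyl anion equivalent; C4 adds 6-exo-dig to the proximal sp carbon C3, used as acceptor like the enone carbon of a Stetter reaction, while the enaminol O–H proton goes to C1'' in a concerted Conia-ene-like syn addition (hence E in 8); loss of the carbene frees ketone 8, and only then is DBU added (so that 6 is never exposed to it) to shift the benzylic, allylic, α-oxy C2–H to C1'', the 4-pyranone being the thermodynamic sink; the closest known reaction types are the carbene-catalysed intramolecular hydroacylation of aryl-substituted 2-(propargyloxy)benzaldehydes and the base-induced isomerisation of 3-arylideneflavanones to 3-benzylflavones; both stereo elements (C2 and C3=C1'') vanish in 9.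

**Step 4**
Reactants: 9 2-[2,4-bis(benzyloxy)phenyl]-3-(3-hydroxy-3-methylbutyl)-5,7-dimethoxy-4H-chromen-4-one
Product: 11 5-O-methylcyclointegrin, via debenzylated triol 10 (not isolated)
Conditions: H2 (1 atm), Pd/C (10 wt % Pd), EtOAc, rt; purge with N2; then p-TsOH·H2O (20 mol %), 70 °C, same flask
Reagents that add atoms: none
Why: Hydrogenolysis of both benzyl aryl ethers (the tetrasubstituted C2=C3 bond and the tertiary alcohol are untouched at 1 atm) is followed by an acid-catalysed SN1 cycloetherification in which the C3'' cation forms reversibly, only the 2'-OH can reach it, four of the eight ring atoms are held cisoid by the C2–aryl unit, the gem-dimethyl group helps closure, and side products (alkenes, O4-alkylated pyrylium salt) re-enter the equilibrium under catalytic acid, so the neutral oxocine collects as in the acid cyclisation of 3-prenyl-2'-hydroxyflavones.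

**Step 5**
Reactants: 11 5-O-methylcyclointegrin
Product: 12 cyclointegrin
Conditions: BCl3 (3 equiv), CH2Cl2, −78 to −10 °C; H2O quench
Reagents that add atoms: none
Why: In this chelation-controlled Lewis acid ether cleavage boron binds between the C4 carbonyl oxygen and the peri 5-methoxy oxygen and chloride removes that methyl group, whereas the 7-methoxy group and the oxocine ether have no neighbouring carbonyl for chelation and stay intact at low temperature.

**Compound list**
1 | 2-methylpent-4-yn-2-ol | C#CCC(C)(C)O | starting material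
2 | 2,4-bis(benzyloxy)benzaldehyde | O=Cc1ccc(OCc2ccccc2)cc1OCc1ccccc1 | starting material
3 | dilithio alkynolate (lithium 5-lithio-2-methylpent-4-yn-2-olate) | [Li]C#CCC(C)(C)O[Li] | intermediate (not isolated)
4 | rac-1-[2,4-bis(benzyloxy)phenyl]-5-methylhex-2-yne-1,5-diol | OC(C#CCC(C)(C)O)c1ccc(OCc2ccccc2)cc1OCc1ccccc1 | intermediate
5 | 2-hydroxy-4,6-dimethoxybenzaldehyde | COc1cc(O)c(C=O)c(OC)c1 | starting material
6 | rac-2-({1-[2,4-bis(benzyloxy)phenyl]-5-hydroxy-5-methylhex-2-yn-1-yl}oxy)-4,6-dimethoxybenzaldehyde | COc1cc(OC)c(C=O)c(OC(C#CCC(C)(C)O)c2ccc(OCc3ccccc3)cc2OCc2ccccc2)c1 | intermediate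
7 | Breslow enaminol of 6: the formyl carbon has become C(OH)=C2 of a 3-mesityl-4,5-dimethyl-2,3-dihydrothiazole (racemic) | OC(=C1SC(C)=C(C)N1c1c(C)cc(C)cc1C)c1c(OC)cc(OC)cc1OC(C#CCC(C)(C)O)c1ccc(OCc2ccccc2)cc1OCc1ccccc1 | intermediate (not isolated)
8 | rac-(3E)-2-[2,4-bis(benzyloxy)phenyl]-3-(3-hydroxy-3-methylbutylidene)-5,7-dimethoxy-2,3-dihydro-4H-chromen-4-one | COc1cc(OC)c2C(=O)/C(=C/CC(C)(C)O)C(Oc2c1)c1ccc(OCc2ccccc2)cc1OCc1ccccc1 | intermediate (not isolated)
9 | 2-[2,4-bis(benzyloxy)phenyl]-3-(3-hydroxy-3-methylbutyl)-5,7-dimethoxy-4H-chromen-4-one | COc1cc(OC)c2c(=O)c(CCC(C)(C)O)c(oc2c1)-c1ccc(OCc2ccccc2)cc1OCc1ccccc1 | intermediate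
10 | 2-(2,4-dihydroxyphenyl)-3-(3-hydroxy-3-methylbutyl)-5,7-dimethoxy-4H-chromen-4-one | COc1cc(OC)c2c(=O)c(CCC(C)(C)O)c(oc2c1)-c1ccc(O)cc1O | intermediate (not isolated)
11 | 5-O-methylcyclointegrin (cyclointegrin with OMe in place of the 5-OH) | COc1cc(OC)c2c(=O)c3c(oc2c1)-c1ccc(O)cc1OC(C)(C)CC3 | intermediate
12 | cyclointegrin (no stereocentre) | COc1cc(O)c2c(=O)c3c(oc2c1)-c1ccc(O)cc1OC(C)(C)CC3 | target

**Total step count:** 5. **Longest linear sequence:** 5 (steps 1 to 5).

**Most likely to fail, in this order: step 3, step 4, step 2.**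

Step 3 is the weakest point.
- The formyl group of 6 is electron-rich and flanked by two alkoxy groups.
- An alkyl-substituted alkyne is a poorer acceptor than the aryl alkynes on which this hydroacylation is known.
- Compound 8 can lose acetone by a vinylogous retro-aldol reaction before DBU has moved the double bond.

The fallback keeps the acyl anion but offers it a true carbonyl acceptor. It sets out from 6 and comes back at 12. Ph3PAuNTf2 (2 mol %) in wet 1,4-dioxane hydrates the alkyne at C3 only, because the tertiary hydroxyl adds 5-endo-dig and the dihydrofuran is hydrolysed. This gives the keto aldehyde F1. 2-(Pentafluorophenyl)-6,7-dihydro-5H-pyrrolo[2,1-c][1,2,4]triazol-2-ium tetrafluoroborate and Et3N then close ring C by an aldehyde–ketone crossed benzoin reaction to the 3-hydroxyflavanone F2. SOCl2 in pyridine removes both tertiary hydroxyl groups (any exocyclic C3=C1'' isomer is moved into the ring with DBU) and gives the 3-prenylflavone F3. BCl3 with C6HMe5 at −78 to 0 °C takes off both benzyl groups and the 5-O-methyl group, leaves the 7-methoxy group, and gives integrin F4. Catalytic p-TsOH in warm EtOAc closes ring D to 12.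

Step 4 comes next. The eight-membered ring may lose against E1 proton loss or against alkylation of the C4 carbonyl oxygen. The fallback replaces reversible cation capture by an irreversible, electrophile-driven etherification of the alkene. It sets out from 10, which is then isolated after the hydrogenolysis, and comes back at 11. p-TsOH in refluxing toluene with removal of water gives on purpose the alkene 5-O-methylintegrin F5. Hg(OCOCF3)2 in MeNO2 at 0 °C adds the 2'-oxygen to the tertiary carbon (Markovnikov phenoxymercuration) and gives the organomercurial F6. NaBH4 in aqueous NaOH replaces mercury by hydrogen and would also undo any aryl mercuration.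

Step 2 is third. The alkoxyphosphonium salt of the very electron-rich carbinol can ionise, and the cation can then be taken up by a ring carbon of 5 or by the hydrazide. The fallback forms the other C–O bond of the same ether, aryl carbon to oxygen, so that C2 never becomes cationic. It sets out from 4 and comes back at 6. NaH (1 equiv) in DMF at 0 °C deprotonates the more acidic secondary hydroxyl. The alkoxide then displaces fluoride from 2-fluoro-4,6-dimethoxybenzaldehyde, used as a bought reagent (SNAr ortho to the formyl group, rt to 50 °C). No compound outside the list is made (F0).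

**Further compounds**
F0 | step 2 | none | none
F1 | step 3 | rac-2-({1-[2,4-bis(benzyloxy)phenyl]-5-hydroxy-5-methyl-2-oxohexyl}oxy)-4,6-dimethoxybenzaldehyde | COc1cc(OC)c(C=O)c(OC(C(=O)CCC(C)(C)O)c2ccc(OCc3ccccc3)cc2OCc2ccccc2)c1
F2 | step 3 | 2-[2,4-bis(benzyloxy)phenyl]-3-hydroxy-3-(3-hydroxy-3-methylbutyl)-5,7-dimethoxy-2,3-dihydro-4H-chromen-4-one (racemic, both diastereomers) | COc1cc(OC)c2C(=O)C(O)(CCC(C)(C)O)C(Oc2c1)c1ccc(OCc2ccccc2)cc1OCc1ccccc1
F3 | step 3 | 2-[2,4-bis(benzyloxy)phenyl]-5,7-dimethoxy-3-(3-methylbut-2-en-1-yl)-4H-chromen-4-one | COc1cc(OC)c2c(=O)c(CC=C(C)C)c(oc2c1)-c1ccc(OCc2ccccc2)cc1OCc1ccccc1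
F4 | step 3 | integrin, 2-(2,4-dihydroxyphenyl)-5-hydroxy-7-methoxy-3-(3-methylbut-2-en-1-yl)-4H-chromen-4-one | COc1cc(O)c2c(=O)c(CC=C(C)C)c(oc2c1)-c1ccc(O)cc1O
F5 | step 4 | 5-O-methylintegrin, 2-(2,4-dihydroxyphenyl)-5,7-dimethoxy-3-(3-methylbut-2-en-1-yl)-4H-chromen-4-one | COc1cc(OC)c2c(=O)c(CC=C(C)C)c(oc2c1)-c1ccc(O)cc1O
F6 | step 4 | rac-5-O-methylcyclointegrin carrying HgOCOCF3 at C2'' | COc1cc(OC)c2c(=O)c3c(oc2c1)-c1ccc(O)cc1OC(C)(C)C([Hg]OC(=O)C(F)(F)F)C3
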